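**Plan**

1. Retrosynthetic cuts, in order: (a) O1–C8a of the flavanone ring C, an aryl C–O bond; (b) the C2–O bond of the resulting open (S)-aldol, back to the C2=C3 alkene of an (E)-chalcone; (c) the pyranone O–C2 bond and C2=C3 unsaturation of the flavone unit, back to a 2'-hydroxychalcone; (d) both chalcone C=C bonds (Claisen–Schmidt); (e) the C6–O–aryl diaryl ether (SNAr on 4-fluorobenzaldehyde); (f) C4a–C4 (Friedel–Crafts acetylation).
2. Forward: ring A is bought whole as the symmetric 4-bromo-2,6-dimethoxyphenol; acetylation, first chalcone, diaryl ether and second chalcone follow; the flavone pyranone ring closes first (step 5), the flavanone ring C last (step 7); one global deprotection ends the route.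
3. Enabling feature: in ring A, C8a (the carbon that carries O1) is para to C6 (diaryl ether oxygen) and ortho to C4a (which bears the C4 carbonyl). C8a can therefore arrive as the para-bromine of the symmetric phenol, its C–Br bond is activated and pre-coordinated by the C4 carbonyl, and the C2 hydroxyl can reach it only through a six-membered ring.
4. Stereochemistry: the only stereocentre, C2, is set on the open chain by copper/Josiphos-catalysed enantioselective beta-borylation of the chalcone and stereoretentive C–B oxidation. The ring closure forms the other C–O bond of O1, so the labile para-oxybenzylic C2–O bond is never broken.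
5. Oxygen differentiation: 5-OMe and 7-OMe come from the two methoxy groups of the phenol; the C4 carbonyl later singles out 5-OMe for BCl3 cleavage together with the benzyl ethers.

Key step: step 7

Remark (numbering): flavanone locants (O1, C2, C3, C4, C4a, C5 to C8, C8a) are used for the corresponding atoms of all open-chain precursors.

Remark (assumption): the Josiphos antipode used in step 6 is taken to be the one whose copper boryl complex attacks the C2 enantioface that leads to the (S)-carbinol; both antipodes are sold, and the sense is to be fixed on the first run by Mosher ester analysis of 11.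

**Route**

Step 1
Reactants: 1 4-bromo-2,6-dimethoxyphenol
Product: 2 3-acetyl-4-bromo-2,6-dimethoxyphenyl acetate
Conditions: Ac2O (3 equiv), TfOH (10 mol%), MeNO2, 0 °C to rt
Reagents that add atoms: acetic anhydride, CC(=O)OC(C)=O
Why: Friedel–Crafts acylation: after fast O-acetylation the acylium equivalent attacks the only free kind of ring position, ortho to one methoxy group and para to the other, and since the two such positions (future C4a and C8) are equivalent by the symmetry of 1 a single ketone should result, the absence of a strong Lewis acid keeping both methyl ethers intact.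

Step 2
Reactants: 2 3-acetyl-4-bromo-2,6-dimethoxyphenyl acetate; 3 4-(benzyloxy)benzaldehyde
Product: 4 (E)-chalcone with free C6 phenol
Conditions: KOH (5 equiv), EtOH, rt; then aq. HCl
Reagents that add atoms: none
Why: Claisen–Schmidt condensation (aldol addition, then E1cB dehydration) of the methyl ketone with the non-enolisable aldehyde should give the thermodynamic (E)-enone, while the excess hydroxide saponifies the aryl acetate in the same pot and frees the C6 phenol.

Step 3
Reactants: 4 (E)-chalcone with free C6 phenol; 5 4-fluorobenzaldehyde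
Product: 6 chalcone diaryl ether aldehyde
Conditions: K2CO3 (2 equiv), DMF, 110 °C
Reagents that add atoms: none
Why: Nucleophilic aromatic substitution: the C6 phenoxide adds para to the formyl group of 5 and expels fluoride through a Meisenheimer intermediate, a reaction type that tolerates phenols flanked by two methoxy groups, and neither the enone nor the far less activated C8a–Br should compete.

Step 4
Reactants: 6 chalcone diaryl ether aldehyde; 7 1-[2,4-bis(benzyloxy)-6-hydroxyphenyl]ethan-1-one
Product: 8 bis-chalcone
Conditions: KOH (aq. 50%), EtOH/THF, rt; then aq. HCl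
Reagents that add atoms: none
Why: Claisen–Schmidt condensation of the enolate of 7 with the aryl aldehyde should give the second (E)-chalcone, the first enone having no methyl ketone and no free ortho-hydroxyl so that it passes unchanged.

Step 5
Reactants: 8 bis-chalcone
Product: 9 flavone carrying the ring A chalcone
Conditions: I2 (10 mol%), DMSO, 120 °C
Reagents that add atoms: none
Why: Iodine-catalysed oxidative cyclisation of a 2'-hydroxychalcone (oxa-Michael closure, alpha-iodination, loss of HI, DMSO reoxidising HI to I2) builds the flavone, while the ring A chalcone, whose ketone has no ortho-hydroxyl (C5 is OMe, C8a is Br), cannot cyclise and is carried on as a masked aldol.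

Step 6
Reactants: 9 flavone carrying the ring A chalcone
Product: 11 (S)-beta-hydroxy ketone (open-chain aldol), via (S)-beta-boryl ketone 10 (not isolated)
Conditions: CuCl (5 mol%), NaOtBu (8 mol%), Josiphos SL-J001 (5 mol%, antipode as in the remark), B2pin2 (1.1 equiv), MeOH (2 equiv), THF, rt; then NaBO3·4H2O, THF/H2O, rt
Reagents that add atoms: bis(pinacolato)diboron, CC1(C)OB(OC1(C)C)B1OC(C)(C)C(C)(C)O1 (boryl group of 10); sodium perborate tetrahydrate, [Na+].[O-]OB=O.O.O.O.O (hydroxyl oxygen of 11)
Why: Copper-catalysed enantioselective conjugate borylation of an acyclic enone: the Josiphos-bound copper boryl adds to one enantioface of C2 of the ordinary chalcone, which is far more electrophilic than the vinylogous-ester C2=C3 of the flavone, methanol protonates the copper enolate, and perborate oxidation replaces boron by oxygen with retention, which sets C2 as S.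

Step 7
Reactants: 11 (S)-beta-hydroxy ketone (open-chain aldol)
Product: 12 protected (2S)-flavanone–flavone
Conditions: NiBr2·glyme (10 mol%), 4,4'-di-tert-butyl-2,2'-bipyridine (10 mol%), quinuclidine (1.5 equiv), nBu4NBr, DMA (0.02 M), undivided cell, reticulated vitreous carbon anode, nickel-foam cathode, constant current, rt
Reagents that add atoms: none
Why: Cathodic reduction of divalent nickel gives a low-valent (zerovalent or monovalent) bipyridine nickel species that inserts into the C8a–Br bond, which is activated and pre-coordinated by the ortho C4 carbonyl; the C2 hydroxyl, deprotonated by quinuclidine, displaces bromide to give a seven-membered aryl nickel alkoxide, and anodic oxidation to trivalent nickel triggers C(sp2)–O reductive elimination that forms O1–C8a. The closest known reaction type is the nickel-electrocatalytic (paired-electrolysis) O-arylation of aliphatic alcohols with aryl bromides, here run intramolecularly. Ring C closes by reductive elimination from the seven-membered nickelacycle, formally a six-membered exo closure of O1 onto C8a; no other ring size is within reach of the tether. No new stereocentre is formed, and C2 keeps its S configuration because neither C2–O nor C2–H is broken, in contrast to a closure at C2. The step needs etherification to outrun dehydration to the chalcone, retro-aldol cleavage, beta-hydride elimination and hydrodebromination, and it must leave the flavone unreduced. Room temperature, a weak amine base, intramolecular delivery of the alkoxide by the chelating ortho carbonyl, and a catalyst reduced at a potential well positive of the flavone should secure this, and the methyl ether on C5 prevents a ring A phenoxide from deactivating C8a–Br.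

Step 8
Reactants: 12 protected (2S)-flavanone–flavone
Product: 13 CNP0269971.1 (target)
Conditions: BCl3 (8 equiv), pentamethylbenzene (10 equiv), CH2Cl2, −78 to 0 °C; then MeOH, aq. NaHCO3
Reagents that add atoms: none
Why: Lewis-acid ether cleavage: BCl3 removes the three benzyl groups as benzyl cations trapped by pentamethylbenzene and cleaves only the methyl ether peri to the C4 carbonyl (5-OMe) through a six-membered boron chelate, which should leave the unchelated 7-OMe, the diaryl ether and, at low temperature, the C2 stereocentre untouched.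

**Compound list**

1 | 4-bromo-2,6-dimethoxyphenol | COc1cc(Br)cc(OC)c1O | starting material
2 | 3-acetyl-4-bromo-2,6-dimethoxyphenyl acetate | CC(=O)Oc1c(OC)cc(Br)c(C(C)=O)c1OC | intermediate
3 | 4-(benzyloxy)benzaldehyde | O=Cc1ccc(OCc2ccccc2)cc1 | starting material
4 | (E)-3-[4-(benzyloxy)phenyl]-1-(6-bromo-3-hydroxy-2,4-dimethoxyphenyl)prop-2-en-1-one | COc1cc(Br)c(C(=O)/C=C/c2ccc(OCc3ccccc3)cc2)c(OC)c1O | intermediate
5 | 4-fluorobenzaldehyde | O=Cc1ccc(F)cc1 | starting material
6 | 4-(3-{(E)-3-[4-(benzyloxy)phenyl]prop-2-enoyl}-4-bromo-2,6-dimethoxyphenoxy)benzaldehyde | COc1cc(Br)c(C(=O)/C=C/c2ccc(OCc3ccccc3)cc2)c(OC)c1Oc1ccc(C=O)cc1 | intermediate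
7 | 1-[2,4-bis(benzyloxy)-6-hydroxyphenyl]ethan-1-one | CC(=O)c1c(O)cc(OCc2ccccc2)cc1OCc1ccccc1 | starting material
8 | (E)-1-[2,4-bis(benzyloxy)-6-hydroxyphenyl]-3-[4-(3-{(E)-3-[4-(benzyloxy)phenyl]prop-2-enoyl}-4-bromo-2,6-dimethoxyphenoxy)phenyl]prop-2-en-1-one | COc1cc(Br)c(C(=O)/C=C/c2ccc(OCc3ccccc3)cc2)c(OC)c1Oc1ccc(/C=C/C(=O)c2c(O)cc(OCc3ccccc3)cc2OCc2ccccc2)cc1 | intermediate
9 | 5,7-bis(benzyloxy)-2-[4-(3-{(E)-3-[4-(benzyloxy)phenyl]prop-2-enoyl}-4-bromo-2,6-dimethoxyphenoxy)phenyl]-4H-chromen-4-one | COc1cc(Br)c(C(=O)/C=C/c2ccc(OCc3ccccc3)cc2)c(OC)c1Oc1ccc(-c2cc(=O)c3c(OCc4ccccc4)cc(OCc4ccccc4)cc3o2)cc1 | intermediate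
10 | 5,7-bis(benzyloxy)-2-[4-(3-{(3S)-3-[4-(benzyloxy)phenyl]-3-(4,4,5,5-tetramethyl-1,3,2-dioxaborolan-2-yl)propanoyl}-4-bromo-2,6-dimethoxyphenoxy)phenyl]-4H-chromen-4-one | COc1cc(Br)c(C(=O)C[C@@H](c2ccc(OCc3ccccc3)cc2)B2OC(C)(C)C(C)(C)O2)c(OC)c1Oc1ccc(-c2cc(=O)c3c(OCc4ccccc4)cc(OCc4ccccc4)cc3o2)cc1 | intermediate (not isolated)
11 | 5,7-bis(benzyloxy)-2-[4-(3-{(3S)-3-[4-(benzyloxy)phenyl]-3-hydroxypropanoyl}-4-bromo-2,6-dimethoxyphenoxy)phenyl]-4H-chromen-4-one | COc1cc(Br)c(C(=O)C[C@@H](c2ccc(OCc3ccccc3)cc2)O)c(OC)c1Oc1ccc(-c2cc(=O)c3c(OCc4ccccc4)cc(OCc4ccccc4)cc3o2)cc1 | intermediate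
12 | (2S)-2-[4-(benzyloxy)phenyl]-6-{4-[5,7-bis(benzyloxy)-4-oxo-4H-chromen-2-yl]phenoxy}-5,7-dimethoxy-2,3-dihydro-4H-chromen-4-one | COc1cc2c(c(OC)c1Oc1ccc(-c3cc(=O)c4c(OCc5ccccc5)cc(OCc5ccccc5)cc4o3)cc1)C(=O)C[C@@H](c1ccc(OCc3ccccc3)cc1)O2 | intermediate
13 | (2S)-6-[4-(5,7-dihydroxy-4-oxo-4H-chromen-2-yl)phenoxy]-5-hydroxy-2-(4-hydroxyphenyl)-7-methoxy-2,3-dihydro-4H-chromen-4-one (CNP0269971.1) | COc1cc2c(c(O)c1Oc1ccc(-c3cc(=O)c4c(O)cc(O)cc4o3)cc1)C(=O)C[C@@H](c1ccc(O)cc1)O2 | target

**Totals**

Total step count: 8. Longest linear sequence: 8 steps (from 1).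

**Steps most likely to fail**

Step 7. The aldol may dehydrate to the chalcone or undergo retro-aldol cleavage before the ring closes, and the aryl nickel intermediate may be protonated (hydrodebromination) or undergo oxidative addition too slowly at the crowded bromide. The fallback changes the oxidation level and uses thermal copper catalysis. It sets out from 11: chelation-directed reduction with Me4NBH(OAc)3 in MeCN/AcOH at −30 °C (Evans–Saksena conditions, intramolecular hydride delivery that leaves the flavone carbonyl alone) should give the anti-(1S,3S)-1,3-diol F1, which has no enolisable ketone and so cannot dehydrate or cleave. Ullmann-type O-arylation (CuI, 3,4,7,8-tetramethyl-1,10-phenanthroline, Cs2CO3, toluene, 100 °C), in which only the C2 hydroxyl can reach C8a through a six-membered ring, should then give the (2S,4S)-flavan-4-ol F2. Dess–Martin periodinane (NaHCO3, CH2Cl2, rt) reoxidises C4, and the route is rejoined at 12.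

Step 6. Facial selectivity may be poor on an enone whose aryl ketone is twisted by two ortho substituents, and the copper boryl may also attack C8a–Br. The fallback introduces the oxygen by asymmetric nucleophilic epoxidation instead of boron. It sets out from 9: Juliá–Colonna epoxidation with poly-D-leucine, urea–hydrogen peroxide and DBU in THF should give the (2S,3R)-epoxy ketone F3. Regioselective reductive opening of the C(alpha)–O bond with sodium phenylselenotriethoxyborate (PhSeSePh, NaBH4, EtOH, AcOH, 0 °C) keeps the C2–O bond and its configuration, and the route is rejoined at 11.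

Step 8. The Lewis acid may ionise the para-oxybenzylic C2–O1 bond (ring opening and loss of configuration), cleave the 7-OMe as well, or allow C-benzylation of the electron-rich rings. The fallback separates the two deprotections and removes the benzyl groups under neutral conditions. It sets out from 12: hydrogenolysis (H2, Pd/C, EtOAc/THF, rt) should give the 5-O-methyl triphenol F4, and anhydrous MgI2 in THF at 40 °C, which demethylates only next to a chelating carbonyl, then cleaves the 5-OMe; the route is rejoined at 13.

**Further compounds**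

F1 | step 7 | 5,7-bis(benzyloxy)-2-[4-(3-{(1S,3S)-3-[4-(benzyloxy)phenyl]-1,3-dihydroxypropyl}-4-bromo-2,6-dimethoxyphenoxy)phenyl]-4H-chromen-4-one | COc1cc(Br)c([C@@H](O)C[C@@H](c2ccc(OCc3ccccc3)cc2)O)c(OC)c1Oc1ccc(-c2cc(=O)c3c(OCc4ccccc4)cc(OCc4ccccc4)cc3o2)cc1
F2 | step 7 | 5,7-bis(benzyloxy)-2-[4-({(2S,4S)-2-[4-(benzyloxy)phenyl]-4-hydroxy-5,7-dimethoxy-3,4-dihydro-2H-chromen-6-yl}oxy)phenyl]-4H-chromen-4-one | COc1cc2c(c(OC)c1Oc1ccc(-c3cc(=O)c4c(OCc5ccccc5)cc(OCc5ccccc5)cc4o3)cc1)[C@@H](O)C[C@@H](c1ccc(OCc3ccccc3)cc1)O2
F3 | step 6 | 5,7-bis(benzyloxy)-2-{4-[3-({(2S,3R)-3-[4-(benzyloxy)phenyl]oxiran-2-yl}carbonyl)-4-bromo-2,6-dimethoxyphenoxy]phenyl}-4H-chromen-4-one | COc1cc(Br)c(C(=O)[C@H]2O[C@@H]2c2ccc(OCc3ccccc3)cc2)c(OC)c1Oc1ccc(-c2cc(=O)c3c(OCc4ccccc4)cc(OCc4ccccc4)cc3o2)cc1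
F4 | step 8 | (2S)-6-[4-(5,7-dihydroxy-4-oxo-4H-chromen-2-yl)phenoxy]-2-(4-hydroxyphenyl)-5,7-dimethoxy-2,3-dihydro-4H-chromen-4-one | COc1cc2c(c(OC)c1Oc1ccc(-c3cc(=O)c4c(O)cc(O)cc4o3)cc1)C(=O)C[C@@H](c1ccc(O)cc1)O2
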